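**Plan**

1. Retrosynthesis: the quinone is the oxidised form of hydroquinone 21. Its benzenoid ring is cut at the bond between the two OMe-bearing carbons, giving the (Z)-ene-1,4-dione 18, which is the oxidatively opened form of the 2,5-disubstituted furan in 16.
2. Enabling feature: the quinone ring is four contiguous oxygenated carbons, C(=O)–C(OMe)=C(OMe)–C(=O), closed by a C(R)=CH unit. The C(=O)–C(R)=CH–C(=O) part is a furan in disguise. The two OMe carbons are its side-chain carbons, CH2OMe (nucleophile) and CH(OMe)2 (electrophile), already at the oxidation level of the hydroquinone keto tautomer.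
3. The furyl–chroman C–C bond is kept. The pyran ring is cut at C3=C4 (chromene 15), by intramolecular Wittig reaction of phosphonium salt 7 with chloroketone 13.
4. Forward order: ring A unit 7 (five steps) and furan 13 (three steps) are joined with closure of the pyran ring (step 9). The furan is opened (step 11), the hydroquinone ring is closed last (step 12), then debenzylation and oxidation follow.
5. Stereochemistry: the single stereocentre (chroman C3, S) comes from iridium-catalysed asymmetric hydrogenation of the C3=C4 bond of 15 (step 10) and is not touched afterwards.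

Key step: step 12

Remarks: 1 and 8 are taken as commercially available. In step 10 the ligand enantiomer is the one that delivers the (S)-chroman; this is to be fixed on a test run.

**Route**

Step 1
Reactants: 1 2-hydroxy-3,4-dimethoxybenzaldehyde
Product: 2 2-(benzyloxy)-3,4-dimethoxybenzaldehyde
Conditions: BnBr, K2CO3, DMF, 60 °C
Reagents that add atoms: benzyl bromide (BrCc1ccccc1)
Why: Williamson ether synthesis; the phenoxide is benzylated, which masks the future C8 hydroxyl as the only benzyl ether of the route.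

Step 2
Reactants: 2 2-(benzyloxy)-3,4-dimethoxybenzaldehyde
Product: 4 2-(benzyloxy)-3,4-dimethoxyphenol, via aryl formate 3 (not isolated)
Conditions: mCPBA, CH2Cl2, rt; then K2CO3 (cat.), MeOH, rt
Reagents that add atoms: 3-chloroperoxybenzoic acid (OOC(=O)c1cccc(Cl)c1)
Why: Dakin-type Baeyer–Villiger oxidation; the electron-rich aryl group (ortho- and para-alkoxy) migrates to oxygen and methanolysis of the formate frees the phenol whose oxygen becomes the pyran oxygen.

Step 3
Reactants: 4 2-(benzyloxy)-3,4-dimethoxyphenol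
Product: 5 3-(benzyloxy)-2-hydroxy-4,5-dimethoxybenzaldehyde
Conditions: MgCl2, Et3N, (CH2O)n, MeCN, reflux
Reagents that add atoms: formaldehyde as paraformaldehyde (C=O)
Why: Magnesium-mediated ortho-formylation (Casnati–Skattebøl); the magnesium phenoxide delivers formaldehyde to the only free ortho carbon and a second formaldehyde accepts hydride.

Step 4
Reactants: 5 3-(benzyloxy)-2-hydroxy-4,5-dimethoxybenzaldehyde
Product: 6 2-(benzyloxy)-6-(hydroxymethyl)-3,4-dimethoxyphenol
Conditions: NaBH4, MeOH/THF, 0 °C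
Reagents that add atoms: none
Why: Borohydride reduction of the aldehyde to the benzylic alcohol; nothing else in 5 is reducible under these conditions.

Step 5
Reactants: 6 2-(benzyloxy)-6-(hydroxymethyl)-3,4-dimethoxyphenol
Product: 7 {[3-(benzyloxy)-2-hydroxy-4,5-dimethoxyphenyl]methyl}triphenylphosphonium bromide
Conditions: PPh3·HBr, MeCN, reflux
Reagents that add atoms: triphenylphosphine hydrobromide ([Br-].[PH+](c1ccccc1)(c1ccccc1)c1ccccc1)
Why: Acid-promoted substitution of the ortho-hydroxybenzylic alcohol by triphenylphosphine through the ortho-quinone methide, the usual entry to (2-hydroxybenzyl)phosphonium salts.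

Step 6
Reactants: 8 4-bromofuran-2-carbaldehyde
Product: 9 4-bromo-2-(dimethoxymethyl)furan
Conditions: HC(OMe)3, p-TsOH·H2O (cat.), MeOH, rt; Et3N quench
Reagents that add atoms: trimethyl orthoformate (COC(OC)OC)
Why: Acid-catalysed acetalisation with the orthoformate as water scavenger; it protects the aldehyde from the organolithium steps and installs the carbon that later acts as the electrophile.

Step 7
Reactants: 9 4-bromo-2-(dimethoxymethyl)furan
Product: 11 3-bromo-5-(dimethoxymethyl)-2-(methoxymethyl)furan, via 2-furyllithium 10 (not isolated)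
Conditions: LiN(i-Pr)2, THF, −78 °C; then ClCH2OMe, −78 → 0 °C
Reagents that add atoms: chloromethyl methyl ether (COCCl)
Why: Deprotonative lithiation at the furan α-carbon flanked by ring oxygen and bromine (the most acidic C–H, which leaves no driving force for bromine migration), then SN2 alkylation.

Step 8
Reactants: 11 3-bromo-5-(dimethoxymethyl)-2-(methoxymethyl)furan
Product: 13 2-chloro-1-[5-(dimethoxymethyl)-2-(methoxymethyl)furan-3-yl]ethan-1-one, via 3-furyllithium 12 (not isolated)
Conditions: n-BuLi, THF, −78 °C; then ClCH2C(O)N(OMe)Me, −78 → −20 °C; H2O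
Reagents that add atoms: 2-chloro-N-methoxy-N-methylacetamide (CON(C)C(=O)CCl)
Why: Bromine–lithium exchange gives the 3-furyllithium regiospecifically, and acylation by the N-methoxy-N-methylamide stops at the ketone through the chelated tetrahedral intermediate.

Step 9
Reactants: 7 {[3-(benzyloxy)-2-hydroxy-4,5-dimethoxyphenyl]methyl}triphenylphosphonium bromide; 13 2-chloro-1-[5-(dimethoxymethyl)-2-(methoxymethyl)furan-3-yl]ethan-1-one
Product: 15 8-(benzyloxy)-3-[5-(dimethoxymethyl)-2-(methoxymethyl)furan-3-yl]-6,7-dimethoxy-2H-chromene, via aryloxy ketone phosphonium salt 14 (not isolated)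
Conditions: K2CO3, MeCN, rt → 70 °C
Reagents that add atoms: none
Why: O-alkylation of the phenoxide by the α-chloroketone, then intramolecular Wittig olefination of the benzylic ylide with the ketone, closes the pyran ring and fixes the alkene at C3=C4.

Step 10
Reactants: 15 8-(benzyloxy)-3-[5-(dimethoxymethyl)-2-(methoxymethyl)furan-3-yl]-6,7-dimethoxy-2H-chromene
Product: 16 (3S)-8-(benzyloxy)-3-[5-(dimethoxymethyl)-2-(methoxymethyl)furan-3-yl]-6,7-dimethoxy-3,4-dihydro-2H-chromene
Conditions: H2 (50 bar), [Ir(cod)(L)][B(C6H3-3,5-(CF3)2)4] (2 mol %), L = 4-tert-butyl-2-[2-(diphenylphosphino)phenyl]-4,5-dihydrooxazole (single enantiomer), CH2Cl2, rt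
Reagents that add atoms: none
Why: Iridium–phosphinooxazoline asymmetric hydrogenation of a trisubstituted aryl alkene of the 3-aryl-2H-chromene class; the chiral ligand sets C3 by face-selective hydrogen delivery, while the benzyl ether and furan should stay intact under homogeneous conditions.

Step 11
Reactants: 16 (3S)-8-(benzyloxy)-3-[5-(dimethoxymethyl)-2-(methoxymethyl)furan-3-yl]-6,7-dimethoxy-3,4-dihydro-2H-chromene
Product: 18 (3Z)-4-[(3S)-8-(benzyloxy)-6,7-dimethoxy-3,4-dihydro-2H-chromen-3-yl]-1,1,6-trimethoxyhex-3-ene-2,5-dione, via furan endoperoxide 17 (not isolated)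
Conditions: O2, hν (visible), tetraphenylporphyrin (cat.), CH2Cl2, −78 °C; then Me2S, −78 °C → rt
Reagents that add atoms: oxygen (O=O)
Why: Singlet-oxygen [4+2] cycloaddition to the furan and reductive cleavage of the endoperoxide give the cis-enedione with the Z geometry inherited from the ring; the arene, benzyl ether and acetal should not react.

Step 12
Reactants: 18 (3Z)-4-[(3S)-8-(benzyloxy)-6,7-dimethoxy-3,4-dihydro-2H-chromen-3-yl]-1,1,6-trimethoxyhex-3-ene-2,5-dione
Product: 21 5-[(3S)-8-(benzyloxy)-6,7-dimethoxy-3,4-dihydro-2H-chromen-3-yl]-2,3-dimethoxybenzene-1,4-diol, via enol silane 19 (not isolated), via cyclohexenedione 20 (not isolated)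
Conditions: Me3SiOTf (2.5 equiv), i-Pr2NEt (1.5 equiv), CH2Cl2, −78 → 0 °C, Ar; then MeOH, aq citric acid
Reagents that add atoms: none
Why: Proposed new method: Me3SiOTf/i-Pr2NEt turns the methoxymethyl ketone (CH2OMe is the only enolisable α-position of that carbonyl) into enol silane 19, Me3SiOTf then ionises the dimethyl acetal to an oxocarbenium ion, and the enol silane carbon attacks it in an intramolecular Mukaiyama-type aldol addition to give 20, the keto tautomer of the hydroquinone, which aromatises by two enolisations. The closest known reaction types are the one-pot enol silane formation and Mukaiyama addition of ketones to dimethyl acetals under Me3SiOTf and amine, and the aldol ring closure by which ring-opened 5-(hydroxymethyl)furfural gives benzene-1,2,4-triol. The six-membered carbocycle closes in the 6-(enolendo)-exo-trig mode, with the two reacting carbons held in reach by the Z C=C bond inherited from the furan. No stereocentre results (the two CH(OMe) centres of 20 vanish on aromatisation) and chroman C3 is a spectator. The step needs the acetal, not the ketone, to act as electrophile, which silyl triflate activation secures and which suppresses five-ring aldol closure; it also needs aromatisation to beat β-loss of methanol, which the dienone-to-phenol driving force secures.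

Step 13
Reactants: 21 5-[(3S)-8-(benzyloxy)-6,7-dimethoxy-3,4-dihydro-2H-chromen-3-yl]-2,3-dimethoxybenzene-1,4-diol
Product: 23 2-[(3S)-8-hydroxy-6,7-dimethoxy-3,4-dihydro-2H-chromen-3-yl]-5,6-dimethoxycyclohexa-2,5-diene-1,4-dione, via debenzylated hydroquinone 22 (not isolated)
Conditions: H2 (1 atm), Pd/C (palladium on carbon), EtOAc, rt; filter under Ar; then Ag2O, Et2O, rt
Reagents that add atoms: none
Why: Hydrogenolysis of the benzyl ether, then oxidation by Ag2O of the hydroquinone, which is far more easily oxidised than the ring A monophenol, gives the quinone without touching the stereocentre.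

**Compound list**

1 | 2-hydroxy-3,4-dimethoxybenzaldehyde | COc1ccc(C=O)c(O)c1OC | starting material
2 | 2-(benzyloxy)-3,4-dimethoxybenzaldehyde | COc1ccc(C=O)c(OCc2ccccc2)c1OC | intermediate
3 | 2-(benzyloxy)-3,4-dimethoxyphenyl formate | COc1ccc(OC=O)c(OCc2ccccc2)c1OC | intermediate (not isolated)
4 | 2-(benzyloxy)-3,4-dimethoxyphenol | COc1ccc(O)c(OCc2ccccc2)c1OC | intermediate
5 | 3-(benzyloxy)-2-hydroxy-4,5-dimethoxybenzaldehyde | COc1cc(C=O)c(O)c(OCc2ccccc2)c1OC | intermediate
6 | 2-(benzyloxy)-6-(hydroxymethyl)-3,4-dimethoxyphenol | COc1cc(CO)c(O)c(OCc2ccccc2)c1OC | intermediate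
7 | {[3-(benzyloxy)-2-hydroxy-4,5-dimethoxyphenyl]methyl}triphenylphosphonium bromide | COc1cc(C[P+](c2ccccc2)(c2ccccc2)c2ccccc2)c(O)c(OCc2ccccc2)c1OC.[Br-] | intermediate
8 | 4-bromofuran-2-carbaldehyde | O=Cc1cc(Br)co1 | starting material
9 | 4-bromo-2-(dimethoxymethyl)furan | COC(OC)c1cc(Br)co1 | intermediate
10 | [3-bromo-5-(dimethoxymethyl)furan-2-yl]lithium | [Li]c1oc(C(OC)OC)cc1Br | intermediate (not isolated)
11 | 3-bromo-5-(dimethoxymethyl)-2-(methoxymethyl)furan | COCc1oc(C(OC)OC)cc1Br | intermediate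
12 | [5-(dimethoxymethyl)-2-(methoxymethyl)furan-3-yl]lithium | [Li]c1cc(C(OC)OC)oc1COC | intermediate (not isolated)
13 | 2-chloro-1-[5-(dimethoxymethyl)-2-(methoxymethyl)furan-3-yl]ethan-1-one | COCc1oc(C(OC)OC)cc1C(=O)CCl | intermediate
14 | ({3-(benzyloxy)-2-[2-[5-(dimethoxymethyl)-2-(methoxymethyl)furan-3-yl]-2-oxoethoxy]-4,5-dimethoxyphenyl}methyl)triphenylphosphonium bromide | COCc1oc(C(OC)OC)cc1C(=O)COc1c(C[P+](c2ccccc2)(c2ccccc2)c2ccccc2)cc(OC)c(OC)c1OCc1ccccc1.[Br-] | intermediate (not isolated)
15 | 8-(benzyloxy)-3-[5-(dimethoxymethyl)-2-(methoxymethyl)furan-3-yl]-6,7-dimethoxy-2H-chromene | COCc1oc(C(OC)OC)cc1C2=Cc3cc(OC)c(OC)c(OCc4ccccc4)c3OC2 | intermediate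
16 | (3S)-8-(benzyloxy)-3-[5-(dimethoxymethyl)-2-(methoxymethyl)furan-3-yl]-6,7-dimethoxy-3,4-dihydro-2H-chromene | COCc1oc(C(OC)OC)cc1[C@H]2COc3c(cc(OC)c(OC)c3OCc4ccccc4)C2 | intermediate
17 | (3S)-8-(benzyloxy)-3-[4-(dimethoxymethyl)-1-(methoxymethyl)-2,3,7-trioxabicyclo[2.2.1]hept-5-en-6-yl]-6,7-dimethoxy-3,4-dihydro-2H-chromene (mixture at the bridgeheads) | COCC12OOC(C(OC)OC)(O1)C=C2[C@H]3COc4c(cc(OC)c(OC)c4OCc5ccccc5)C3 | intermediate (not isolated)
18 | (3Z)-4-[(3S)-8-(benzyloxy)-6,7-dimethoxy-3,4-dihydro-2H-chromen-3-yl]-1,1,6-trimethoxyhex-3-ene-2,5-dione | COCC(=O)/C(=C\C(=O)C(OC)OC)[C@H]1COc2c(cc(OC)c(OC)c2OCc3ccccc3)C1 | intermediate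
19 | (3Z)-4-[(3S)-8-(benzyloxy)-6,7-dimethoxy-3,4-dihydro-2H-chromen-3-yl]-1,1,6-trimethoxy-5-[(trimethylsilyl)oxy]hexa-3,5-dien-2-one (enol ether geometry not defined) | COC=C(O[Si](C)(C)C)/C(=C\C(=O)C(OC)OC)[C@H]1COc2c(cc(OC)c(OC)c2OCc3ccccc3)C1 | intermediate (not isolated)
20 | 2-[(3S)-8-(benzyloxy)-6,7-dimethoxy-3,4-dihydro-2H-chromen-3-yl]-5,6-dimethoxycyclohex-2-ene-1,4-dione (mixture at C5 and C6) | COC1C(OC)C(=O)C=C([C@H]2COc3c(cc(OC)c(OC)c3OCc4ccccc4)C2)C1=O | intermediate (not isolated)
21 | 5-[(3S)-8-(benzyloxy)-6,7-dimethoxy-3,4-dihydro-2H-chromen-3-yl]-2,3-dimethoxybenzene-1,4-diol | COc1c(OC)c(O)cc([C@H]2COc3c(cc(OC)c(OC)c3OCc4ccccc4)C2)c1O | intermediate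
22 | 5-[(3S)-8-hydroxy-6,7-dimethoxy-3,4-dihydro-2H-chromen-3-yl]-2,3-dimethoxybenzene-1,4-diol | COc1c(OC)c(O)cc([C@H]2COc3c(cc(OC)c(OC)c3O)C2)c1O | intermediate (not isolated)
23 | 2-[(3S)-8-hydroxy-6,7-dimethoxy-3,4-dihydro-2H-chromen-3-yl]-5,6-dimethoxycyclohexa-2,5-diene-1,4-dione | COC1=C(OC)C(=O)C([C@H]2COc3c(cc(OC)c(OC)c3O)C2)=CC1=O | target

**Step count and risks**

Total steps: 13. Longest linear sequence: 10 (steps 1–5 and 9–13).

Steps most likely to fail:

1. Step 12 (proposed new method). Ionisation of the acetal next to a carbonyl may be slow. Z-to-E isomerisation of the enedione or five-ring aldol closure onto a ketone could then overtake, and enolisation through the γ-hydrogen at chroman C3 would erode the stereocentre. The fallback uses known chemistry, sets out from 18 and returns at 22. Aqueous trifluoroacetic acid in THF hydrolyses the acetal of 18 to the keto-aldehyde (3Z)-4-[(3S)-8-(benzyloxy)-6,7-dimethoxy-3,4-dihydro-2H-chromen-3-yl]-6-methoxy-2,5-dioxohex-3-enal F1. The free aldehyde needs no ionisation, and acid-catalysed intramolecular aldol addition of the methoxymethyl ketone enol to it, followed by tautomerisation, gives 5-[(3S)-8-(benzyloxy)-6,7-dimethoxy-3,4-dihydro-2H-chromen-3-yl]-3-methoxybenzene-1,2,4-triol F2. Ag2O oxidises this to 5-[(3S)-8-(benzyloxy)-6,7-dimethoxy-3,4-dihydro-2H-chromen-3-yl]-2-hydroxy-3-methoxycyclohexa-2,5-diene-1,4-dione F3. Its single acidic hydroxyl is methylated with Me3SiCHN2 in MeOH/toluene to 2-[(3S)-8-(benzyloxy)-6,7-dimethoxy-3,4-dihydro-2H-chromen-3-yl]-5,6-dimethoxycyclohexa-2,5-diene-1,4-dione F4. Hydrogenation of F4 over Pd/C under the conditions of step 13 reduces the quinone and cleaves the benzyl ether, giving 22.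

2. Step 10. Facial selectivity on the hindered trisubstituted alkene may be poor, or the acidic iridium hydride may cleave the acetal. The fallback replaces catalyst control by resolution, sets out from 15 and returns at 16. Hydrogenation over Pd/C with added pyridine (benzyl ether retained) in EtOAc gives racemic 8-(benzyloxy)-3-[5-(dimethoxymethyl)-2-(methoxymethyl)furan-3-yl]-6,7-dimethoxy-3,4-dihydro-2H-chromene F5. Preparative chromatography on a chiral stationary phase separates 16 from the (3R)-8-(benzyloxy)-3-[5-(dimethoxymethyl)-2-(methoxymethyl)furan-3-yl]-6,7-dimethoxy-3,4-dihydro-2H-chromene F6, which is discarded.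

3. Step 9. The phenoxide may lose triphenylphosphine (ortho-quinone methide formation), or C-alkylation of the ylide may compete with O-alkylation, before the ring can close. The fallback replaces the Wittig closure by a carbonyl–carbonyl coupling, sets out from 5 and 13 and returns at 15. K2CO3 in acetone at rt joins 5 and 13 to 3-(benzyloxy)-2-{2-[5-(dimethoxymethyl)-2-(methoxymethyl)furan-3-yl]-2-oxoethoxy}-4,5-dimethoxybenzaldehyde F7. Intramolecular McMurry coupling (TiCl4, Zn, pyridine, THF, reflux) of its aldehyde and ketone then gives 15; steps 4 and 5 are not needed in this case.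

Further compounds

F1 | step 12 | (3Z)-4-[(3S)-8-(benzyloxy)-6,7-dimethoxy-3,4-dihydro-2H-chromen-3-yl]-6-methoxy-2,5-dioxohex-3-enal | COCC(=O)/C(=C\C(=O)C=O)[C@H]1COc2c(cc(OC)c(OC)c2OCc3ccccc3)C1
F2 | step 12 | 5-[(3S)-8-(benzyloxy)-6,7-dimethoxy-3,4-dihydro-2H-chromen-3-yl]-3-methoxybenzene-1,2,4-triol | COc1c(O)c(O)cc([C@H]2COc3c(cc(OC)c(OC)c3OCc4ccccc4)C2)c1O
F3 | step 12 | 5-[(3S)-8-(benzyloxy)-6,7-dimethoxy-3,4-dihydro-2H-chromen-3-yl]-2-hydroxy-3-methoxycyclohexa-2,5-diene-1,4-dione | COC1=C(O)C(=O)C=C([C@H]2COc3c(cc(OC)c(OC)c3OCc4ccccc4)C2)C1=O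
F4 | step 12 | 2-[(3S)-8-(benzyloxy)-6,7-dimethoxy-3,4-dihydro-2H-chromen-3-yl]-5,6-dimethoxycyclohexa-2,5-diene-1,4-dione | COC1=C(OC)C(=O)C=C([C@H]2COc3c(cc(OC)c(OC)c3OCc4ccccc4)C2)C1=O
F5 | step 10 | racemic 8-(benzyloxy)-3-[5-(dimethoxymethyl)-2-(methoxymethyl)furan-3-yl]-6,7-dimethoxy-3,4-dihydro-2H-chromene | COCc1oc(C(OC)OC)cc1C2COc3c(cc(OC)c(OC)c3OCc4ccccc4)C2
F6 | step 10 | (3R)-8-(benzyloxy)-3-[5-(dimethoxymethyl)-2-(methoxymethyl)furan-3-yl]-6,7-dimethoxy-3,4-dihydro-2H-chromene | COCc1oc(C(OC)OC)cc1[C@@H]2COc3c(cc(OC)c(OC)c3OCc4ccccc4)C2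
F7 | step 9 | 3-(benzyloxy)-2-{2-[5-(dimethoxymethyl)-2-(methoxymethyl)furan-3-yl]-2-oxoethoxy}-4,5-dimethoxybenzaldehyde | COCc1oc(C(OC)OC)cc1C(=O)COc1c(C=O)cc(OC)c(OC)c1OCc1ccccc1
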